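The plan cuts C3–C3a and C1–C8a, the two bonds by which the cyclopentane (ring A) hangs on the cycloheptane (ring B). The feature used is the vicinal trans pair C3a/C8a next to C4: these atoms are the β- and α-carbons of a C8 ketone. One operation on a preformed enone therefore adds a methallyl unit to C3a, anti to the C4 isopropyl group, and an aldehyde to C8a, anti to the new chain. The precursor is a 4-isopropylcyclohept-2-enone that already carries C4, C5 and C7 in their final configuration. Its quaternary C7 leaves C8a as the only enolisable site. Ring A is closed afterwards by metathesis, and C8 is then deoxygenated.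

Key step: step 15

Remark on locants and faces: the azulene locants of the target are used for every compound. β is the face of C8a–H and α the face of C3a–H, so the target has 4α-isopropyl, 5β-acyloxy, 7α-OH, 7β-CH3 and an α-epoxide.
Remark on configuration: C4 and C5 are trans on ring B. Along the chain C3a–C4–C5–C6 this is a syn aldol relationship, (2R,3S) in the adduct, which requires the (R)-benzyloxazolidinone. (S)-Citramalic acid supplies C7, and its descriptor changes from S to R only when C8 loses its oxygen.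
Remark on protecting groups: the C7 oxygen is carried as a benzyl ether, not a silyl ether. A silyl group there could migrate to the neighbouring C8 alkoxide formed during deoxygenation. The benzyl group is removed in the last step together with the phenol benzyl ether, so it adds no step.
Remark on reagents: (phenylselanyl)acetaldehyde is not a stock chemical and is prepared within the route.
Assumption: the aldol carbinol carbon C1 and the later C8 carbinol carbon form without control. Both are erased afterwards and are left undefined in the SMILES.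

Step 1
Reactants: 1 (S)-citramalic acid
Product: 2 2-[(4S)-2,2,4-trimethyl-5-oxo-1,3-dioxolan-4-yl]acetic acid
Conditions: 2,2-dimethoxypropane, p-TsOH (cat.), rt
Reagents that add atoms: 2,2-dimethoxypropane, COC(C)(C)OC
Why: Acid-catalysed acetal exchange closes the favoured five-membered dioxolanone over the tertiary hydroxyl and its own carboxyl, which protects C7–O and C8 together, leaves the C5 carboxyl free and does not touch the C7 stereocentre.

Step 2
Reactants: 2 dioxolanone acid
Product: 4 (3S)-3-hydroxy-3-methyloxolan-2-one, via hydroxyethyl dioxolanone 3 (not isolated)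
Conditions: BH3·THF, THF, 0 °C → rt; MeOH; then p-TsOH (cat.), CH2Cl2, rt
Reagents that add atoms: none
Why: Borane reduces a free carboxylic acid much faster than the ester-like dioxolanone carbonyl, and acid-catalysed translactonisation of 3 then expels acetone to give a non-enolisable γ-lactone in which C5 and C8 are differentiated.

Step 3
Reactants: 4 hydroxy lactone
Product: 5 (3S)-3-(benzyloxy)-3-methyloxolan-2-one
Conditions: NaH, BnBr, Bu4NI (cat.), DMF, 0 °C → rt
Reagents that add atoms: benzyl bromide, BrCc1ccccc1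
Why: Williamson etherification of the tertiary alkoxide is safe because the lactone has no α-hydrogen, and the benzyl ether cannot migrate to a C8 alkoxide later and tolerates TiCl4 at low temperature.

Step 4
Reactants: 5 benzyloxy lactone
Product: 6 (2S)-2-(benzyloxy)-4-hydroxy-N-methoxy-N,2-dimethylbutanamide
Conditions: Me(MeO)NH·HCl, i-PrMgCl, THF, −20 → 0 °C; aq. NH4Cl
Reagents that add atoms: N,O-dimethylhydroxylamine hydrochloride, CNOC.Cl
Why: Aminolysis of the lactone by the magnesium amide (Weinreb amide formation) opens the ring as its magnesium alkoxide and fixes C8 at the acyl level that step 12 needs.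

Step 5
Reactants: 6 hydroxy amide
Product: 7 (2S)-2-(benzyloxy)-N-methoxy-N,2-dimethyl-4-oxobutanamide
Conditions: Dess–Martin periodinane, CH2Cl2, 0 °C → rt
Reagents that add atoms: none
Why: Dess–Martin oxidation gives the C5 aldehyde under near-neutral conditions fast enough to forestall relactonisation, and the quaternary C7 cannot epimerise.

Step 6
Reactants: 8 (4R)-4-benzyl-1,3-oxazolidin-2-one; 9 3-methylbutanoyl chloride
Product: 10 (4R)-4-benzyl-3-(3-methylbutanoyl)-1,3-oxazolidin-2-one
Conditions: n-BuLi, THF, −78 °C; then 9, −78 → 0 °C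
Reagents that add atoms: none
Why: N-Acylation of the deprotonated auxiliary by the acid chloride is the standard entry to the aldol donor and leaves the auxiliary stereocentre untouched.

Step 7
Reactants: 10 N-isovaleryl oxazolidinone; 7 aldehyde
Product: 12 (4R)-4-benzyl-3-[(2R,3S,5S)-5-(benzyloxy)-3-hydroxy-6-[methoxy(methyl)amino]-5-methyl-6-oxo-2-(propan-2-yl)hexanoyl]-1,3-oxazolidin-2-one, via Z-dibutylboron enolate 11 (not isolated)
Conditions: Bu2BOTf, Et3N, CH2Cl2, −78 → 0 °C; 7, −78 → 0 °C; H2O2, MeOH, pH 7 buffer, 0 °C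
Reagents that add atoms: none
Why: Evans syn-aldol reaction, in which soft enolisation gives Z-enolate 11, and this reacts through a closed chair transition state on the face left open by the benzyl group of the (R)-auxiliary, so that C4 and C5 are set together in the syn relationship that becomes trans on ring B, the remote C7 centre having little influence.

Step 8
Reactants: 12 aldol adduct
Product: 13 (4R)-4-benzyl-3-[(2R,3S,5S)-5-(benzyloxy)-3-[(tert-butyldimethylsilyl)oxy]-6-[methoxy(methyl)amino]-5-methyl-6-oxo-2-(propan-2-yl)hexanoyl]-1,3-oxazolidin-2-one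
Conditions: TBSOTf, 2,6-lutidine, CH2Cl2, 0 °C
Reagents that add atoms: tert-butyldimethylsilyl triflate, CC(C)(C)[Si](C)(C)OS(=O)(=O)C(F)(F)F
Why: Silylation with the triflate overcomes the hindrance next to the isopropyl-bearing carbon and, done promptly, also blocks γ-lactonisation of the C5 hydroxyl onto the C8 amide and retro-aldol cleavage.

Step 9
Reactants: 13 silylated imide
Product: 14 (2S,4S,5S)-2-(benzyloxy)-4-[(tert-butyldimethylsilyl)oxy]-5-(hydroxymethyl)-N-methoxy-N,2,6-trimethylheptanamide
Conditions: LiBH4, H2O (1 equiv), Et2O, 0 °C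
Reagents that add atoms: none
Why: Reductive removal of the auxiliary works because LiBH4 reduces the activated imide carbonyl far faster than the tertiary, α-quaternary N-methoxy-N-methylamide, so only C3a reaches the alcohol level and C4 is not epimerised.

Step 10
Reactants: 14 primary alcohol
Product: 15 (2S,4S,5R)-2-(benzyloxy)-4-[(tert-butyldimethylsilyl)oxy]-5-formyl-N-methoxy-N,2,6-trimethylheptanamide
Conditions: Dess–Martin periodinane, CH2Cl2, 0 °C → rt
Reagents that add atoms: none
Why: Dess–Martin oxidation gives the α-branched aldehyde without base, so the C4 stereocentre is kept (its descriptor changes by priority only).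

Step 11
Reactants: 15 aldehyde
Product: 16 (2S,4S,5S)-2-(benzyloxy)-4-[(tert-butyldimethylsilyl)oxy]-N-methoxy-N,2-dimethyl-5-(propan-2-yl)hept-6-enamide
Conditions: Ph3PCH3Br, KOt-Bu, THF, 0 °C; then 15, −78 → 0 °C
Reagents that add atoms: methyltriphenylphosphonium bromide, C[P+](c1ccccc1)(c1ccccc1)c1ccccc1.[Br-]
Why: Wittig methylenation with the non-stabilised ylide is fast at low temperature, which outruns epimerisation at C4, and the hindered amide is inert to the ylide.

Step 12
Reactants: 16 alkenyl amide; 17 vinylmagnesium bromide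
Product: 18 (4S,6S,7S)-4-(benzyloxy)-6-[(tert-butyldimethylsilyl)oxy]-4-methyl-7-(propan-2-yl)nona-1,8-dien-3-one
Conditions: 17 (3 equiv), THF, 0 °C → rt; inverse quench into cold 1 M HCl
Reagents that add atoms: none
Why: Weinreb ketone synthesis, in which the N-methoxy-N-methylamide accepts one vinyl group only, the C7 benzyloxy oxygen helps to bind magnesium, and the acidic inverse quench keeps the liberated amine protonated so that it cannot add to the new enone.

Step 13
Reactants: 18 dienone
Product: 19 (4S,5S,7S)-7-(benzyloxy)-5-[(tert-butyldimethylsilyl)oxy]-7-methyl-4-(propan-2-yl)cyclohept-2-en-1-one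
Conditions: second-generation Grubbs catalyst RuCl2(=CHPh)(PCy3)(SIMes) (5 mol %), CH2Cl2 (2 mM), reflux
Reagents that add atoms: none
Why: Ring-closing metathesis starts at the electron-rich terminal alkene and closes onto the acryloyl unit with loss of ethylene, the quaternary C7 favouring the folded conformer, to give the C3a=C8a enone in ring B without touching a stereocentre.

Step 14
Reactants: 20 benzeneselenenyl chloride; 21 ethyl vinyl ether
Product: 23 (phenylselanyl)acetaldehyde, via α-chloro ether 22 (not isolated)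
Conditions: CH2Cl2, −78 → 0 °C; then H2O, NaHCO3, THF, rt
Reagents that add atoms: water, O
Why: Electrophilic selenenylation of an enol ether places selenium on the terminal carbon and chloride on the oxygen-bearing carbon, and mild hydrolysis of 22 releases the α-seleno aldehyde, which is used fresh.

Step 15
Reactants: 19 cycloheptenone; 24 methallyltrimethylsilane; 23 (phenylselanyl)acetaldehyde
Product: 26 (2S,3S,4S,5S,7S)-7-(benzyloxy)-5-[(tert-butyldimethylsilyl)oxy]-2-[1-hydroxy-2-(phenylselanyl)ethyl]-7-methyl-3-(2-methylprop-2-en-1-yl)-4-(propan-2-yl)cycloheptan-1-one, via trichlorotitanium enolate 25 (not isolated)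
Conditions: TiCl4 (1.2 equiv), CH2Cl2, −78 °C; 24 (1.1 equiv); then 23 (2 equiv), −78 → −40 °C; H2O
Reagents that add atoms: none
Why: TiCl4 binds the C8 carbonyl (helped by the C7 benzyloxy oxygen), the π-nucleophile 24 attacks the β-carbon C3a, chloride removes the silyl group, and enolate 25 then adds through C8a to aldehyde 23. This is a tandem Hosomi–Sakurai conjugate allylation and titanium aldol addition, a known three-component route to trans-2,3-disubstituted cycloalkanones, and it closes no ring. C3a is set by the adjacent C4 stereocentre, because the isopropyl group shields the α face and the silane enters from the β face. C8a is set by the new C3a chain, because the aldehyde meets the enolate on the opposite (α) face and so gives the trans pair, while the carbinol carbon C1 forms without control and is erased in step 16. Regioselectivity is built in, since C7 is quaternary and the enolate arises only at C8a, and chemoselectivity is secured by using barely more than one equivalent of 24, so that little silane remains to allylate 23. The TBS and benzyl ethers tolerate TiCl4 at −78 °C, and chelated titanium enolates of α-benzyloxy ketones are known to be stable at that temperature.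

Step 16
Reactants: 26 β-hydroxy selenide
Product: 28 (2R,3S,4S,5S,7S)-7-(benzyloxy)-5-[(tert-butyldimethylsilyl)oxy]-2-ethenyl-7-methyl-3-(2-methylprop-2-en-1-yl)-4-(propan-2-yl)cycloheptan-1-one, via mesylate 27 (not isolated)
Conditions: MsCl, Et3N, CH2Cl2, −20 → 0 °C
Reagents that add atoms: none
Why: Reductive elimination of a β-hydroxy selenide, in which the mesylate departs with selenium participation so that both C1 epimers give the same terminal vinyl group, while the low temperature keeps the β,γ-alkene out of conjugation and C8a intact (its descriptor changes by priority only).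

Step 17
Reactants: 28 α-vinyl ketone
Product: 29 (2R,3R,4S,5S,7S)-7-(benzyloxy)-5-[(tert-butyldimethylsilyl)oxy]-2-ethenyl-7-methyl-3-(2-methylprop-2-en-1-yl)-4-(propan-2-yl)cycloheptan-1-ol (C8 epimers)
Conditions: LiAlH4, Et2O, −78 → 0 °C
Reagents that add atoms: none
Why: Hydride 1,2-reduction of the ketone removes the acidity of C8a–H at once, so the vinyl group can no longer slip into conjugation, and the new C8 carbinol centre needs no control because it is removed in step 20.

Step 18
Reactants: 29 dienol
Product: 30 (3aR,4S,5S,7S,8aS)-7-(benzyloxy)-5-[(tert-butyldimethylsilyl)oxy]-2,7-dimethyl-4-(propan-2-yl)-3,3a,4,5,6,7,8,8a-octahydroazulen-8-ol (C8 epimers)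
Conditions: second-generation Grubbs catalyst RuCl2(=CHPh)(PCy3)(SIMes) (5 mol %), CH2Cl2, reflux
Reagents that add atoms: none
Why: Ring-closing metathesis of the vinyl and the methallyl group can only give five-membered ring A with the trisubstituted C1=C2 bond, the trans-diequatorial chains on C3a and C8a lie gauche and within reach, and the free homoallylic alcohol is tolerated.

Step 19
Reactants: 30 bicyclic alcohol
Product: 31 O-[(3aR,4S,5S,7S,8aS)-7-(benzyloxy)-5-[(tert-butyldimethylsilyl)oxy]-2,7-dimethyl-4-(propan-2-yl)-3,3a,4,5,6,7,8,8a-octahydroazulen-8-yl] S-methyl dithiocarbonate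
Conditions: NaH, THF, 0 °C → rt; CS2; MeI
Reagents that add atoms: carbon disulfide, S=C=S; iodomethane, CI
Why: Xanthate formation through the sodium alkoxide copes with the hindered C8 hydroxyl, and with a benzyl ether on C7 no silyl group is present that could migrate to the alkoxide.

Step 20
Reactants: 31 xanthate
Product: 32 (3aR,4S,5S,7R,8aS)-7-(benzyloxy)-5-[(tert-butyldimethylsilyl)oxy]-2,7-dimethyl-4-(propan-2-yl)-3,3a,4,5,6,7,8,8a-octahydroazulene
Conditions: Bu3SnH (high concentration), AIBN (cat.), toluene, 90 °C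
Reagents that add atoms: none
Why: Barton–McCombie deoxygenation, in which the secondary C8 radical is reduced by the stannane, a benzyloxy group is no radical leaving group, and closure onto C1=C2 is slow, reversible and would lead only to a strained bridged radical, so clean formation of C8H2 is expected.

Step 21
Reactants: 32 silyl ether
Product: 33 (3aR,4S,5S,7R,8aS)-7-(benzyloxy)-2,7-dimethyl-4-(propan-2-yl)-3,3a,4,5,6,7,8,8a-octahydroazulen-5-ol
Conditions: Bu4NF, THF, rt → 45 °C
Reagents that add atoms: none
Why: Fluoride-mediated desilylation frees only the C5 hydroxyl because the C7 oxygen is still benzylated.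

Step 22
Reactants: 33 C5 alcohol; 34 4-(benzyloxy)benzoyl chloride
Product: 35 (3aR,4S,5S,7R,8aS)-7-(benzyloxy)-2,7-dimethyl-4-(propan-2-yl)-3,3a,4,5,6,7,8,8a-octahydroazulen-5-yl 4-(benzyloxy)benzoate
Conditions: Et3N, DMAP (cat.), CH2Cl2, rt
Reagents that add atoms: none
Why: DMAP-catalysed acylation meets a single free, equatorial secondary hydroxyl, so no selectivity is needed and C5 keeps its configuration.

Step 23
Reactants: 35 alkene ester
Product: 36 (1S,2R,3aR,4S,5S,7R,8aS)-7-(benzyloxy)-1,2-epoxy-2,7-dimethyl-4-(propan-2-yl)decahydroazulen-5-yl 4-(benzyloxy)benzoate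
Conditions: m-CPBA, CH2Cl2, 0 °C
Reagents that add atoms: m-chloroperoxybenzoic acid, OOC(=O)c1cccc(Cl)c1
Why: Prilezhaev epoxidation of the only alkene, where the trans fusion locks ring A as an envelope with C3a bent to the α face, so that α attack on C1=C2 is staggered to the allylic bonds at C8a and C3 whereas β attack eclipses the pseudoaxial C8a–H and C3–H bonds (torsional steering), which should set C1 and C2 with the oxygen α.

Step 24
Reactants: 36 epoxy bis(benzyl ether)
Product: 37 (1S,2R,3aR,4S,5S,7R,8aS)-1,2-epoxy-7-hydroxy-2,7-dimethyl-4-(propan-2-yl)decahydroazulen-5-yl 4-hydroxybenzoate (CNP0245441.1)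
Conditions: H2 (1 atm), 10% Pd/C, EtOAc, rt
Reagents that add atoms: none
Why: Hydrogenolysis cleaves the aryl and the tertiary alkyl benzyl ether in one neutral operation that spares the ester and the non-benzylic trisubstituted epoxide.

Compound list
1 | (S)-citramalic acid | OC(=O)[C@@](C)(O)CC(=O)O | starting material
2 | 2-[(4S)-2,2,4-trimethyl-5-oxo-1,3-dioxolan-4-yl]acetic acid | O=C1OC(C)(C)O[C@@]1(C)CC(=O)O | intermediate
3 | (5S)-5-(2-hydroxyethyl)-2,2,5-trimethyl-1,3-dioxolan-4-one (not isolated) | O=C1OC(C)(C)O[C@@]1(C)CCO | intermediate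
4 | (3S)-3-hydroxy-3-methyloxolan-2-one | O=C1OCC[C@]1(C)O | intermediate
5 | (3S)-3-(benzyloxy)-3-methyloxolan-2-one | O=C1OCC[C@]1(C)OCc2ccccc2 | intermediate
6 | (2S)-2-(benzyloxy)-4-hydroxy-N-methoxy-N,2-dimethylbutanamide | CON(C)C(=O)[C@@](C)(OCc1ccccc1)CCO | intermediate
7 | (2S)-2-(benzyloxy)-N-methoxy-N,2-dimethyl-4-oxobutanamide | CON(C)C(=O)[C@@](C)(OCc1ccccc1)CC=O | intermediate
8 | (4R)-4-benzyl-1,3-oxazolidin-2-one | O=C1N[C@H](Cc2ccccc2)CO1 | starting material
9 | 3-methylbutanoyl chloride | CC(C)CC(Cl)=O | starting material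
10 | (4R)-4-benzyl-3-(3-methylbutanoyl)-1,3-oxazolidin-2-one | CC(C)CC(=O)N1[C@H](Cc2ccccc2)COC1=O | intermediate
11 | Z-dibutylboron enolate of 10 (not isolated) | CC(C)/C=C(\OB(CCCC)CCCC)N1[C@H](Cc2ccccc2)COC1=O | intermediate
12 | syn-aldol adduct, (2R,3S,5S)-acyl chain on the (4R)-auxiliary, C5–OH free | CC(C)[C@@H](C(=O)N1[C@H](Cc2ccccc2)COC1=O)[C@@H](O)C[C@](C)(OCc1ccccc1)C(=O)N(C)OC | intermediate
13 | C5 TBS ether of 12 | CC(C)[C@@H](C(=O)N1[C@H](Cc2ccccc2)COC1=O)[C@@H](O[Si](C)(C)C(C)(C)C)C[C@](C)(OCc1ccccc1)C(=O)N(C)OC | intermediate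
14 | (2S,4S,5S)-2-(benzyloxy)-4-[(tert-butyldimethylsilyl)oxy]-5-(hydroxymethyl)-N-methoxy-N,2,6-trimethylheptanamide | CC(C)[C@@H](CO)[C@@H](O[Si](C)(C)C(C)(C)C)C[C@](C)(OCc1ccccc1)C(=O)N(C)OC | intermediate
15 | (2S,4S,5R)-2-(benzyloxy)-4-[(tert-butyldimethylsilyl)oxy]-5-formyl-N-methoxy-N,2,6-trimethylheptanamide | CC(C)[C@@H](C=O)[C@@H](O[Si](C)(C)C(C)(C)C)C[C@](C)(OCc1ccccc1)C(=O)N(C)OC | intermediate
16 | (2S,4S,5S)-2-(benzyloxy)-4-[(tert-butyldimethylsilyl)oxy]-N-methoxy-N,2-dimethyl-5-(propan-2-yl)hept-6-enamide | CC(C)[C@@H](C=C)[C@@H](O[Si](C)(C)C(C)(C)C)C[C@](C)(OCc1ccccc1)C(=O)N(C)OC | intermediate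
17 | vinylmagnesium bromide | C=C[Mg]Br | starting material
18 | (4S,6S,7S)-4-(benzyloxy)-6-[(tert-butyldimethylsilyl)oxy]-4-methyl-7-(propan-2-yl)nona-1,8-dien-3-one | CC(C)[C@@H](C=C)[C@@H](O[Si](C)(C)C(C)(C)C)C[C@](C)(OCc1ccccc1)C(=O)C=C | intermediate
19 | (4S,5S,7S)-7-(benzyloxy)-5-[(tert-butyldimethylsilyl)oxy]-7-methyl-4-(propan-2-yl)cyclohept-2-en-1-one | CC(C)[C@H]1C=CC(=O)[C@@](C)(OCc2ccccc2)C[C@@H]1O[Si](C)(C)C(C)(C)C | intermediate
20 | benzeneselenenyl chloride | Cl[Se]c1ccccc1 | starting material
21 | ethyl vinyl ether | C=COCC | starting material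
22 | 1-chloro-1-ethoxy-2-(phenylselanyl)ethane (not isolated) | CCOC(Cl)C[Se]c1ccccc1 | intermediate
23 | (phenylselanyl)acetaldehyde | O=CC[Se]c1ccccc1 | intermediate
24 | methallyltrimethylsilane | C=C(C)C[Si](C)(C)C | starting material
25 | trichlorotitanium C8=C8a enolate with 3aβ-methallyl chain (not isolated) | CC(C)[C@H]1[C@H](CC(C)=C)C=C(O[Ti](Cl)(Cl)Cl)[C@@](C)(OCc2ccccc2)C[C@@H]1O[Si](C)(C)C(C)(C)C | intermediate
26 | (2S,3S,4S,5S,7S)-7-(benzyloxy)-5-[(tert-butyldimethylsilyl)oxy]-2-[1-hydroxy-2-(phenylselanyl)ethyl]-7-methyl-3-(2-methylprop-2-en-1-yl)-4-(propan-2-yl)cycloheptan-1-one | CC(C)[C@H]1[C@H](CC(C)=C)[C@@H](C(O)C[Se]c2ccccc2)C(=O)[C@@](C)(OCc2ccccc2)C[C@@H]1O[Si](C)(C)C(C)(C)C | intermediate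
27 | methanesulfonate of 26 at the C1 hydroxyl (not isolated) | CC(C)[C@H]1[C@H](CC(C)=C)[C@@H](C(OS(C)(=O)=O)C[Se]c2ccccc2)C(=O)[C@@](C)(OCc2ccccc2)C[C@@H]1O[Si](C)(C)C(C)(C)C | intermediate
28 | (2R,3S,4S,5S,7S)-7-(benzyloxy)-5-[(tert-butyldimethylsilyl)oxy]-2-ethenyl-7-methyl-3-(2-methylprop-2-en-1-yl)-4-(propan-2-yl)cycloheptan-1-one | CC(C)[C@H]1[C@H](CC(C)=C)[C@@H](C=C)C(=O)[C@@](C)(OCc2ccccc2)C[C@@H]1O[Si](C)(C)C(C)(C)C | intermediate
29 | (2R,3R,4S,5S,7S)-7-(benzyloxy)-5-[(tert-butyldimethylsilyl)oxy]-2-ethenyl-7-methyl-3-(2-methylprop-2-en-1-yl)-4-(propan-2-yl)cycloheptan-1-ol, C8 epimers | CC(C)[C@H]1[C@H](CC(C)=C)[C@@H](C=C)C(O)[C@@](C)(OCc2ccccc2)C[C@@H]1O[Si](C)(C)C(C)(C)C | intermediate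
30 | (3aR,4S,5S,7S,8aS)-7-(benzyloxy)-5-[(tert-butyldimethylsilyl)oxy]-2,7-dimethyl-4-(propan-2-yl)-3,3a,4,5,6,7,8,8a-octahydroazulen-8-ol, C8 epimers | CC(C)[C@H]1[C@@H]2CC(C)=C[C@H]2C(O)[C@@](C)(OCc3ccccc3)C[C@@H]1O[Si](C)(C)C(C)(C)C | intermediate
31 | S-methyl xanthate of 30 at C8 | CC(C)[C@H]1[C@@H]2CC(C)=C[C@H]2C(OC(=S)SC)[C@@](C)(OCc3ccccc3)C[C@@H]1O[Si](C)(C)C(C)(C)C | intermediate
32 | (3aR,4S,5S,7R,8aS)-7-(benzyloxy)-5-[(tert-butyldimethylsilyl)oxy]-2,7-dimethyl-4-(propan-2-yl)-3,3a,4,5,6,7,8,8a-octahydroazulene | CC(C)[C@H]1[C@@H]2CC(C)=C[C@H]2C[C@@](C)(OCc3ccccc3)C[C@@H]1O[Si](C)(C)C(C)(C)C | intermediate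
33 | (3aR,4S,5S,7R,8aS)-7-(benzyloxy)-2,7-dimethyl-4-(propan-2-yl)-3,3a,4,5,6,7,8,8a-octahydroazulen-5-ol | CC(C)[C@H]1[C@@H]2CC(C)=C[C@H]2C[C@@](C)(OCc3ccccc3)C[C@@H]1O | intermediate
34 | 4-(benzyloxy)benzoyl chloride | O=C(Cl)c1ccc(OCc2ccccc2)cc1 | starting material
35 | (3aR,4S,5S,7R,8aS)-7-(benzyloxy)-2,7-dimethyl-4-(propan-2-yl)-3,3a,4,5,6,7,8,8a-octahydroazulen-5-yl 4-(benzyloxy)benzoate | CC(C)[C@H]1[C@@H]2CC(C)=C[C@H]2C[C@@](C)(OCc3ccccc3)C[C@@H]1OC(=O)c1ccc(OCc3ccccc3)cc1 | intermediate
36 | (1S,2R,3aR,4S,5S,7R,8aS)-7-(benzyloxy)-1,2-epoxy-2,7-dimethyl-4-(propan-2-yl)decahydroazulen-5-yl 4-(benzyloxy)benzoate | CC(C)[C@H]1[C@@H]2C[C@@]3(C)O[C@H]3[C@H]2C[C@@](C)(OCc4ccccc4)C[C@@H]1OC(=O)c1ccc(OCc4ccccc4)cc1 | intermediate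
37 | (1S,2R,3aR,4S,5S,7R,8aS)-1,2-epoxy-7-hydroxy-2,7-dimethyl-4-(propan-2-yl)decahydroazulen-5-yl 4-hydroxybenzoate | CC(C)[C@H]1[C@@H]2C[C@@]3(C)O[C@H]3[C@H]2C[C@@](C)(O)C[C@@H]1OC(=O)c1ccc(O)cc1 | target

Total step count: 24. Longest linear sequence: 22 steps (steps 1–5, 7–13 and 15–24, from (S)-citramalic acid). Steps 6 and 14 are side branches.

Steps most likely to fail

First, step 15. The coupling may stop after the first bond if the enolate is protonated before it is trapped. Left-over silane may consume the aldehyde, the Lewis acid may strip a protecting group, or the facial bias at C3a may be too weak. The fallback forms the same two bonds in two separate operations. It sets out from 19. Conjugate addition of the methallyl cuprate made from methallylmagnesium chloride and CuBr·SMe2, in the presence of Me3SiCl (THF, −78 °C), should give trimethylsilyl enol ether F1, again by attack anti to the isopropyl group. A Mukaiyama aldol addition of this isolated enol ether to 23 (BF3·OEt2, CH2Cl2, −78 °C) then forms C1–C8a anti to the methallyl chain and rejoins the route at 26.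

Second, step 23. Facial selectivity may be poor or reversed if steric approach to the β face outweighs the torsional preference for the α face. The fallback turns a β preference of electrophiles into the α-epoxide. It sets out from 35. NBS in aqueous DME at 0 °C should form the bromonium ion on the β face, and water should open it at the more substituted C2 from the α face. This gives trans-bromohydrin F2. K2CO3 in acetone then closes the ring by displacement of bromide from the α side and rejoins the route at 36.

Third, step 12. Addition to the hindered α-quaternary amide may be sluggish. The basic Grignard reagent may instead cleave the N-methoxy group, or the liberated amine may add to the enone during work-up. The fallback changes the oxidation-level sequence. It sets out from 16. Reduction with i-Bu2AlH (toluene, −78 °C) should give α-benzyloxy aldehyde F3. Addition of 17 (THF, −78 °C) gives allylic alcohol F4 as an inconsequential epimer mixture. Dess–Martin oxidation then rejoins the route at 18.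

Further compounds
F1 | step 15 | {[(3S,4S,5S,7S)-7-(benzyloxy)-5-[(tert-butyldimethylsilyl)oxy]-7-methyl-3-(2-methylprop-2-en-1-yl)-4-(propan-2-yl)cyclohept-1-en-1-yl]oxy}trimethylsilane | CC(C)[C@H]1[C@H](CC(C)=C)C=C(O[Si](C)(C)C)[C@@](C)(OCc2ccccc2)C[C@@H]1O[Si](C)(C)C(C)(C)C
F2 | step 23 | (1R,2R,3aS,4S,5S,7R,8aS)-7-(benzyloxy)-1-bromo-2-hydroxy-2,7-dimethyl-4-(propan-2-yl)decahydroazulen-5-yl 4-(benzyloxy)benzoate (1β-Br, 2α-OH) | CC(C)[C@H]1[C@@H]2C[C@@](C)(O)[C@H](Br)[C@H]2C[C@@](C)(OCc3ccccc3)C[C@@H]1OC(=O)c1ccc(OCc3ccccc3)cc1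
F3 | step 12 | (2S,4S,5S)-2-(benzyloxy)-4-[(tert-butyldimethylsilyl)oxy]-2-methyl-5-(propan-2-yl)hept-6-enal | CC(C)[C@@H](C=C)[C@@H](O[Si](C)(C)C(C)(C)C)C[C@](C)(OCc1ccccc1)C=O
F4 | step 12 | (4S,6S,7S)-4-(benzyloxy)-6-[(tert-butyldimethylsilyl)oxy]-4-methyl-7-(propan-2-yl)nona-1,8-dien-3-ol (C3 epimers) | CC(C)[C@@H](C=C)[C@@H](O[Si](C)(C)C(C)(C)C)C[C@](C)(OCc1ccccc1)C(O)C=C
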